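**Retrosynthetic overview**

- The route rests on ring A: its OH carbon is para to the carbon bearing the ring D ether oxygen, and the CH2CH2 bridge to ring B sits ortho to that ether carbon. This is the pattern left when a 2-aryloxyfuran adds an acyl alkyne and the oxygen bridge opens.
- Last disconnections: the ring B methyl ether (BBr3) and a benzylic C=O on the A–B bridge carbon next to ring A (ionic hydrogenation), leading back to macrocyclic ketone 18.
- Key disconnection: 18 is opened at two ring A C–C bonds (ether carbon to acyl-bearing carbon; OH carbon to its neighbouring CH) to give the seco furan–ynone 16, so ring A and the 18-membered ring form together and last.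
- 16 comes from a Weinreb amide (ynone) and a 5-aryloxy-2-furoate (saponification, decarboxylation) on the ring D phenol.
- Rings B, C and D are bought as benzenes: B–O–C by SNAr on 4-fluorobenzaldehyde, C–CH2CH2–D by Wittig olefination and hydrogenation; the furan is attached next.

Key step: step 10

Remark: the target has no stereocentre; 15, 17 and 19 are transient racemates (17 is drawn as one enantiomer), and 9 is an E/Z mixture that converges in step 5.

**Route**

Step 1
Reactants: 1 3-hydroxy-4-methoxyphenylacetic acid
Product: 3 2-(3-hydroxy-4-methoxyphenyl)-N-methoxy-N-methylacetamide, via acyl imidazolide 2 (not isolated)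
Conditions: CDI (1.05 equiv), THF, rt; then MeNHOMe·HCl, rt
Reagents that add atoms: N,O-dimethylhydroxylamine hydrochloride, CNOC.Cl
Why: Amide coupling through the acyl imidazolide, which forms from the carboxylic acid much faster than CDI acylates the phenol, gives a Weinreb amide that is inert to every step before step 9 and lacks the α-acidity of an ester.

Step 2
Reactants: 3 2-(3-hydroxy-4-methoxyphenyl)-N-methoxy-N-methylacetamide; 4 4-fluorobenzaldehyde
Product: 5 2-[3-(4-formylphenoxy)-4-methoxyphenyl]-N-methoxy-N-methylacetamide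
Conditions: K2CO3, DMF, 120 °C
Reagents that add atoms: none
Why: Nucleophilic aromatic substitution, in which the para-formyl group activates the fluoride toward the guaiacol-type phenoxide, is the standard entry to the B–O–C diaryl ether of bisbibenzyls and leaves the amide untouched.

Step 3
Reactants: 6 3-(benzyloxy)benzyl bromide
Product: 7 [3-(benzyloxy)benzyl]triphenylphosphonium bromide
Conditions: PPh3, PhMe, reflux
Reagents that add atoms: triphenylphosphine, c1ccc(cc1)P(c1ccccc1)c1ccccc1
Why: SN2 quaternisation of triphenylphosphine by a benzylic bromide should give the salt, which precipitates from toluene.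

Step 4
Reactants: 7 [3-(benzyloxy)benzyl]triphenylphosphonium bromide; 5 2-[3-(4-formylphenoxy)-4-methoxyphenyl]-N-methoxy-N-methylacetamide
Product: 9 2-[3-(4-{2-[3-(benzyloxy)phenyl]ethenyl}phenoxy)-4-methoxyphenyl]-N-methoxy-N-methylacetamide (E/Z mixture), via phosphonium ylide 8 (not isolated)
Conditions: K2CO3, 18-crown-6 (cat.), CH2Cl2, reflux
Reagents that add atoms: none
Why: Wittig olefination of the aryl aldehyde by the semi-stabilised benzylide, generated with solid carbonate too weak to deprotonate the amide α-CH2, joins rings C and D, and the alkene geometry is irrelevant because it is saturated in step 5.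

Step 5
Reactants: 9 2-[3-(4-{2-[3-(benzyloxy)phenyl]ethenyl}phenoxy)-4-methoxyphenyl]-N-methoxy-N-methylacetamide
Product: 10 2-[3-{4-[2-(3-hydroxyphenyl)ethyl]phenoxy}-4-methoxyphenyl]-N-methoxy-N-methylacetamide
Conditions: H2 (1 atm), 10% Pd/C, EtOAc/EtOH, rt
Reagents that add atoms: none
Why: Catalytic hydrogenation saturates the stilbene and hydrogenolyses the benzyl ether in one operation, while the diaryl ether and the Weinreb amide should survive at 1 atm and room temperature.

Step 6
Reactants: 10 2-[3-{4-[2-(3-hydroxyphenyl)ethyl]phenoxy}-4-methoxyphenyl]-N-methoxy-N-methylacetamide; 11 methyl 5-bromofuran-2-carboxylate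
Product: 12 methyl 5-{3-[2-(4-{2-methoxy-5-[2-(methoxy(methyl)amino)-2-oxoethyl]phenoxy}phenyl)ethyl]phenoxy}furan-2-carboxylate
Conditions: Cs2CO3, DMF, 100 °C
Reagents that add atoms: none
Why: Nucleophilic aromatic substitution on the furan, whose C5 bromide is activated by the 2-ester, lets the ring D phenoxide form the aryl furyl ether, the established entry to 5-aryloxy-2-furoates.

Step 7
Reactants: 12 methyl 5-{3-[2-(4-{2-methoxy-5-[2-(methoxy(methyl)amino)-2-oxoethyl]phenoxy}phenyl)ethyl]phenoxy}furan-2-carboxylate
Product: 13 5-{3-[2-(4-{2-methoxy-5-[2-(methoxy(methyl)amino)-2-oxoethyl]phenoxy}phenyl)ethyl]phenoxy}furan-2-carboxylic acid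
Conditions: LiOH, THF/MeOH/H2O, rt; then 1 M HCl to pH 3, 0 °C
Reagents that add atoms: lithium hydroxide, [Li+].[OH-]
Why: Saponification cleaves the heteroaryl methyl ester at room temperature while the far less electrophilic Weinreb amide stays intact, and the acceptor-substituted furan tolerates the brief acidification.

Step 8
Reactants: 13 5-{3-[2-(4-{2-methoxy-5-[2-(methoxy(methyl)amino)-2-oxoethyl]phenoxy}phenyl)ethyl]phenoxy}furan-2-carboxylic acid
Product: 14 2-[3-(4-{2-[3-(furan-2-yloxy)phenyl]ethyl}phenoxy)-4-methoxyphenyl]-N-methoxy-N-methylacetamide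
Conditions: Ag2CO3 (10 mol%), AcOH (5 mol%), DMSO, 120 °C
Reagents that add atoms: none
Why: Ag2CO3-catalysed protodecarboxylation of a heteroaryl-2-carboxylic acid, eased here by the electron-rich 5-aryloxyfuran, should release the 2-aryloxyfuran under near-neutral conditions that spare this acid-labile group and the amide.

Step 9
Reactants: 14 2-[3-(4-{2-[3-(furan-2-yloxy)phenyl]ethyl}phenoxy)-4-methoxyphenyl]-N-methoxy-N-methylacetamide
Product: 16 1-[3-(4-{2-[3-(furan-2-yloxy)phenyl]ethyl}phenoxy)-4-methoxyphenyl]but-3-yn-2-one, via magnesium hemiaminal adduct 15 (not isolated)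
Conditions: HC≡CMgBr (4 equiv), THF, 0 °C → rt; inverse quench into ice-cold 1 M aq. NaHSO4/Et2O; dried (Na2SO4), kept cold and dilute, used at once
Reagents that add atoms: ethynylmagnesium bromide, C#C[Mg]Br
Why: In this Weinreb ketone synthesis the acetylide adds once and the chelated adduct 15 holds until the quench, where cold dilute acid protonates the released amine before it can add to the ynone and the short two-phase contact should spare the aryloxyfuran.

Step 10
Reactants: 16 1-[3-(4-{2-[3-(furan-2-yloxy)phenyl]ethyl}phenoxy)-4-methoxyphenyl]but-3-yn-2-one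
Product: 18 macrocyclic ring A phenol ketone (dihydroptychantol A skeleton with ring B OMe and C=O at the A–B bridge carbon attached to ring A), via oxanorbornadiene 17 (not isolated)
Conditions: PhMe (0.5 mM, 16 added by syringe pump over 12 h), BHT (cat.), 100 °C
Reagents that add atoms: none
Why: Proposed new method: the furan, its HOMO raised by the ring D oxygen with the largest coefficient at C5, should add across the tethered ethynyl ketone in a normal-demand intramolecular [4+2] cycloaddition, C5 bonding to the terminal alkyne carbon and the aryloxy-bearing C2 to the acyl-bearing carbon, to give 1-aryloxy-7-oxanorbornadiene 17. The C1–O bridge bond of 17 then ionises to the aryloxy-stabilised oxocarbenium ion and the other bridgehead loses its proton, so the furan oxygen ends as the OH para to the diaryl ether and the step becomes irreversible. The closest known reaction type is the intermolecular Diels–Alder benzannulation of 2-alkoxyfurans with propiolates and ynones, which gives 4-alkoxyphenols acylated ortho to the alkoxy group; a 2-aryloxyfuran closing a macrocycle this way is not known. Ring A is closed by cycloaddition followed by aromatisation, and the 18-membered ring is closed end to end in the same event through the new bond between the ether-bearing and acyl-bearing carbons of ring A, the second new bond (OH carbon to its neighbouring CH) lying outside the macrocycle. The two bridgehead stereocentres of 17 vanish on aromatisation, so no stereocontrol is needed. The step needs ortho regiochemistry (the meta mode would give a 19-membered isomer), which the matched polarisation of donor furan and ynone should secure, and ring closure over oligomerisation, which high dilution in a non-polar solvent should secure while also disfavouring an open zwitterionic Michael pathway.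

Step 11
Reactants: 18 macrocyclic ring A phenol ketone
Product: 20 dihydroptychantol A ring B methyl ether, via benzylic alcohol 19 (not isolated)
Conditions: Et3SiH (4 equiv), CF3CO2H, 0 °C → rt
Reagents that add atoms: none
Why: Ionic hydrogenation should deliver hydride to the protonated aryl ketone to give alcohol 19, which ionises in CF3CO2H to the ortho-aryloxy-stabilised benzylic cation and is reduced again to CH2, with the phenol and aryl ethers inert.

Step 12
Reactants: 20 dihydroptychantol A ring B methyl ether
Product: 21 dihydroptychantol A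
Conditions: BBr3, CH2Cl2, −78 → 0 °C; then H2O
Reagents that add atoms: none
Why: Lewis-acid ether cleavage with BBr3 removes the methyl group by bromide attack at its sp3 carbon, while the two diaryl ethers offer no such carbon and should survive.

**Compound list**

1 | 3-hydroxy-4-methoxyphenylacetic acid | COc1ccc(CC(=O)O)cc1O | starting material
2 | 1-[(3-hydroxy-4-methoxyphenyl)acetyl]imidazole | COc1ccc(CC(=O)n2ccnc2)cc1O | intermediate
3 | 2-(3-hydroxy-4-methoxyphenyl)-N-methoxy-N-methylacetamide | CON(C)C(=O)Cc1ccc(OC)c(O)c1 | intermediate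
4 | 4-fluorobenzaldehyde | O=Cc1ccc(F)cc1 | starting material
5 | 2-[3-(4-formylphenoxy)-4-methoxyphenyl]-N-methoxy-N-methylacetamide | CON(C)C(=O)Cc1ccc(OC)c(Oc2ccc(C=O)cc2)c1 | intermediate
6 | 3-(benzyloxy)benzyl bromide | BrCc1cccc(OCc2ccccc2)c1 | starting material
7 | [3-(benzyloxy)benzyl]triphenylphosphonium bromide | [Br-].c1ccccc1COc1cccc(C[P+](c2ccccc2)(c2ccccc2)c2ccccc2)c1 | intermediate
8 | [3-(benzyloxy)benzylidene]triphenylphosphorane | c1ccccc1COc1cccc(C=P(c2ccccc2)(c2ccccc2)c2ccccc2)c1 | intermediate
9 | 2-[3-(4-{2-[3-(benzyloxy)phenyl]ethenyl}phenoxy)-4-methoxyphenyl]-N-methoxy-N-methylacetamide (E/Z mixture) | CON(C)C(=O)Cc1ccc(OC)c(Oc2ccc(C=Cc3cccc(OCc4ccccc4)c3)cc2)c1 | intermediate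
10 | 2-[3-{4-[2-(3-hydroxyphenyl)ethyl]phenoxy}-4-methoxyphenyl]-N-methoxy-N-methylacetamide | CON(C)C(=O)Cc1ccc(OC)c(Oc2ccc(CCc3cccc(O)c3)cc2)c1 | intermediate
11 | methyl 5-bromofuran-2-carboxylate | COC(=O)c1ccc(Br)o1 | starting material
12 | methyl 5-aryloxyfuran-2-carboxylate of 10 (ring D oxygen on furan C5) | CON(C)C(=O)Cc1ccc(OC)c(Oc2ccc(CCc3cccc(Oc4ccc(C(=O)OC)o4)c3)cc2)c1 | intermediate
13 | 5-aryloxyfuran-2-carboxylic acid corresponding to 12 | CON(C)C(=O)Cc1ccc(OC)c(Oc2ccc(CCc3cccc(Oc4ccc(C(=O)O)o4)c3)cc2)c1 | intermediate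
14 | 2-[3-(4-{2-[3-(furan-2-yloxy)phenyl]ethyl}phenoxy)-4-methoxyphenyl]-N-methoxy-N-methylacetamide | CON(C)C(=O)Cc1ccc(OC)c(Oc2ccc(CCc3cccc(Oc4ccco4)c3)cc2)c1 | intermediate
15 | bromomagnesium alkoxide of the ethynyl adduct of 14 (tetrahedral N,O-hemiaminal, racemic) | CON(C)C(O[Mg]Br)(C#C)Cc1ccc(OC)c(Oc2ccc(CCc3cccc(Oc4ccco4)c3)cc2)c1 | intermediate
16 | 1-[3-(4-{2-[3-(furan-2-yloxy)phenyl]ethyl}phenoxy)-4-methoxyphenyl]but-3-yn-2-one | C#CC(=O)Cc1ccc(OC)c(Oc2ccc(CCc3cccc(Oc4ccco4)c3)cc2)c1 | intermediate
17 | macrocyclic 7-oxabicyclo[2.2.1]hepta-2,5-diene with the ring D oxygen on bridgehead C1 and the bridge carbonyl on C2 (racemic, one enantiomer drawn) | O1[C@H]2C=C[C@@]16Oc3cccc(CCc4ccc(Oc5cc(CC(=O)C6=C2)ccc5OC)cc4)c3 | intermediate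
18 | macrocyclic ring A phenol ketone (ring B OMe; C=O on the bridge carbon attached to ring A) | Oc1ccc2c(c1)C(=O)Cc1ccc(OC)c(c1)Oc1ccc(cc1)CCc1cccc(c1)O2 | intermediate
19 | macrocyclic benzylic alcohol from 18 (racemic) | Oc1ccc2c(c1)C(O)Cc1ccc(OC)c(c1)Oc1ccc(cc1)CCc1cccc(c1)O2 | intermediate
20 | dihydroptychantol A ring B methyl ether | Oc1ccc2c(c1)CCc1ccc(OC)c(c1)Oc1ccc(cc1)CCc1cccc(c1)O2 | intermediate
21 | dihydroptychantol A | Oc1ccc2c(c1)CCc1ccc(O)c(c1)Oc1ccc(cc1)CCc1cccc(c1)O2 | target

**Step count**

Total: 12 steps. Longest linear sequence: 11 steps (steps 1, 2, 4 to 12, from 1).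

**Steps most likely to fail**

1. Step 10 (proposed new method). Intermolecular cycloaddition or oligomerisation may outrun ring closure, the furan C5 may add to the ynone in Michael fashion without closing the second bond, or the ynone may decompose on long heating. The fallback uses known chemistry only, sets out from phenol 10 and comes back at target 21. Phenol 10 is deprotonated with i-PrMgCl and treated with 2-bromo-5-methoxyphenylmagnesium chloride F1 (from 1-bromo-2-iodo-4-methoxybenzene and i-PrMgCl·LiCl, THF, −40 °C), which gives by Weinreb ketone synthesis the 2-bromo-5-methoxyphenyl ketone F2. Et3SiH in CF3CO2H reduces it to the bromo bibenzyl phenol F3. An intramolecular Ullmann ether synthesis (CuI, N,N-dimethylglycine, Cs2CO3, 1,4-dioxane, 100 °C, 2 mM) closes the 18-membered ring at the ring A–O–ring D bond and gives di-O-methyl dihydroptychantol A F4. BBr3 then cleaves both methyl ethers to 21.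

2. Step 9. The liberated N,O-dimethylhydroxylamine may add to the ynone during the quench, the acidic quench may hydrolyse the aryloxyfuran, or the Grignard reagent may enolise the benzylic amide. The fallback sets out from amide 14 and comes back at ynone 16 by an oxidation-state detour. i-Bu2AlH (THF, −78 °C, aq. potassium sodium tartrate work-up) gives the arylacetaldehyde F5. HC≡CMgBr (THF, −78 → 0 °C, NH4Cl quench) gives the racemic propargylic alcohol F6. MnO2 (CH2Cl2, rt) oxidises it under neutral conditions to 16.

3. Step 8. Protodecarboxylation may stall, or the electron-rich furan may degrade during prolonged heating with the acid. The fallback sets out from phenol 10 and comes back at aryloxyfuran 14, replacing steps 6 to 8. SNAr of 10 on 5-bromofuran-2-carbaldehyde (K2CO3, DMF, 80 °C) gives the 5-aryloxyfuran-2-carbaldehyde F7. Catalytic decarbonylation (Pd(OAc)2, 4 Å molecular sieves, cyclohexane, 140 °C, sealed tube) then removes the formyl group to give 14.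

**Further compounds**

F1 | step 10 | 2-bromo-5-methoxyphenylmagnesium chloride | COc1ccc(Br)c([Mg]Cl)c1
F2 | step 10 | 1-(2-bromo-5-methoxyphenyl)-2-[3-{4-[2-(3-hydroxyphenyl)ethyl]phenoxy}-4-methoxyphenyl]ethanone | COc1ccc(Br)c(c1)C(=O)Cc1ccc(OC)c(Oc2ccc(CCc3cccc(O)c3)cc2)c1
F3 | step 10 | 3-{2-[4-(5-[2-(2-bromo-5-methoxyphenyl)ethyl]-2-methoxyphenoxy)phenyl]ethyl}phenol | COc1ccc(Br)c(c1)CCc1ccc(OC)c(Oc2ccc(CCc3cccc(O)c3)cc2)c1
F4 | step 10 | di-O-methyl dihydroptychantol A (OMe on ring A and ring B) | COc1ccc2c(c1)CCc1ccc(OC)c(c1)Oc1ccc(cc1)CCc1cccc(c1)O2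
F5 | step 9 | 2-[3-(4-{2-[3-(furan-2-yloxy)phenyl]ethyl}phenoxy)-4-methoxyphenyl]acetaldehyde | O=CCc1ccc(OC)c(Oc2ccc(CCc3cccc(Oc4ccco4)c3)cc2)c1
F6 | step 9 | 1-[3-(4-{2-[3-(furan-2-yloxy)phenyl]ethyl}phenoxy)-4-methoxyphenyl]but-3-yn-2-ol (racemic) | C#CC(O)Cc1ccc(OC)c(Oc2ccc(CCc3cccc(Oc4ccco4)c3)cc2)c1
F7 | step 8 | 2-[3-(4-{2-[3-(5-formylfuran-2-yloxy)phenyl]ethyl}phenoxy)-4-methoxyphenyl]-N-methoxy-N-methylacetamide | CON(C)C(=O)Cc1ccc(OC)c(Oc2ccc(CCc3cccc(Oc4ccc(C=O)o4)c3)cc2)c1
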